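## Analysis of the target

The target 37 is a dihydrobenzofuran neolignan. Its core is a 2,3-dihydrobenzofuran (O1, C2, C3, C3a, C4–C7, C7a; benzo ring A) that carries a 4-hydroxy-3-methoxyphenyl group (ring B) on C2, an acyloxymethyl carbon (C9) on C3, a three-carbon chain on C5 and a methoxy group on C7. C2 (R) and C3 (S) are the only stereocentres; they are adjacent and trans, the thermodynamically preferred arrangement, but the absolute configuration has to be set deliberately. The two primary alcohols are acylated differently, C9–OH by (E)-4-hydroxycinnamic acid and the chain terminus by (Z)-ferulic acid, so they must be released and esterified one after the other. The sensitive elements are the Z-enoate (isomerised by light and by nucleophiles that add reversibly to an activated acyl derivative), the two enoate esters (no hydrogenolysis, no strong base or hydride late on), three free phenols, and the C2–O1 bond, a para-oxygenated benzylic aryl ether that can ionise in strong acid. The difficulty lies in combining an enantiopure trans-2-aryl-3-(oxymethyl)dihydrobenzofuran, a 5,7-disubstituted ring A and an orthogonal endgame for two esters and three phenols. The route rests on one observation: O1–C7a=C3a is the enol ether of a γ-butyrolactone whose γ- and β-carbons are C2 and C3. A trans-4,5-disubstituted butyrolactone therefore already holds both stereocentres, O1, C9 and ring B, and ring A (C4–C7) can be grown onto its carbonyl carbon and α-carbon.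

## Retrosynthetic reasoning

**37 ⇒ 36.** The three phenols are masked by the same acetal group, so one mild acidic operation ends the synthesis. This acetal is chosen because it survives amide bases, an aryllithium, palladium catalysis and buffered desilylation.

**36 ⇒ 32 + 35.** The chain ester is cut on the alkyl side, O–CH2. In the forward sense the primary carbinol of 32 is activated and displaced by the carboxylate of 35, so the Z-acid is never turned into an acyl electrophile and cannot isomerise by reversible conjugate addition. This ester is made last because it is the most fragile element. 35 comes from 34, and 34 from aldehyde 2 and phosphonate 33 by a Z-selective olefination; the Z-acid can be freed of E isomer before it meets the valuable alcohol.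

**32 ⇒ 31 ⇒ 26 + 30.** The C9 ester is cut at the acyl C–O bond; the robust E-acid 30 tolerates ordinary carbodiimide activation. The two primary alcohols are told apart by two silyl ethers of very different acid lability. The C9 ether is removed first (25 → 26), the chain ether only after C9 is acylated (31 → 32). 30 comes from 28 and 29, and 28 from 27.

**26 ⇒ 25 ⇒ 21 + 24.** The C5–CH2 bond is cut, which points to a B-alkyl cross-coupling of the aryl bromide 21 with the alkylborane 24 (from 23, from 22). At this stage 21 holds a single bromide, so no site selectivity is asked of the palladium catalyst.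

**21 ⇒ 20 ⇒ 17.** The C7–O bond is traced back to the C7 bromide of 17. The two bromides of 17 differ mainly in their relation to O1. A halogen–lithium exchange selects cleanly for the bromide flanked by O1 (18); borylation (19) and oxidation then give the phenol 20. Cross-coupling first at C5 was not chosen as the main line, because oxidative addition would have to discriminate on a small steric difference only.

**17 ⇒ 12 + 14 (key disconnection).** Ring A is opened at C3a–C4 and C7a–C7. In the forward sense the cyclic silyl ketene acetal 12 and the pyrone 14 undergo [4+2] cycloaddition (15), decarboxylation (16) and loss of the silyloxy group. Cutting here removes all of ring A in one operation and touches neither stereocentre. The polarity of the partners dictates that the oxygen-bearing carbon ends up next to a bromine, which is where the methoxy group is needed, and the second bromine lands where the chain is needed. 14 comes from 13.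

**12 ⇒ 11 ⇒ 10 ⇒ 9.** These are functional-group changes on the lactone. C9 is carried as a silyl ether and not as an ester, so the lactone enolate has no acyl group within reach and the later aryllithium step needs no ester tolerance.

**9 ⇒ 8 ⇒ 5 + 2.** The C2–C3 bond (C5–C4 of the lactone) is cut as an aldol bond. The imide 5 (from 3 and 4) is enolised to 6 and adds to aldehyde 2 to give the syn aldol 7, and lactonisation converts the syn relationship into the trans ring relationship of 8. An auxiliary-controlled aldol is preferred over a catalytic anhydride–aldehyde condensation, because the unsubstituted four-carbon diacid unit is not acidic enough for the latter, and over a resolution, because the absolute configuration is then predictable. 2 comes from 1.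

## Alternatives that were turned down

**Alternative 1: aryl radical 5-exo cyclisation with oxygen capture at C9.**
- Disconnection: C3a–C3 and C9–O; the dihydrofuran ring is closed last from the aryl iodide A2, an allyl aryl ether that already holds C2.
- Forward key step: tributylstannane A3 generates the C3a aryl radical from A2, which adds 5-exo to the internal vinyl carbon; the resulting C9 radical is captured by the nitroxyl A4 to give A1.
- For it: it is the shortest of the four routes. Ring A arrives with its methoxy group and a C5 allyl handle, and the C9 oxygen is installed in the ring-forming step.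
- Against it: A2 is an electron-rich 1-arylallyl aryl ether whose C2 configuration must be set and then kept, and such ethers ionise and rearrange easily. C3 is created in the key step with only the C2 aryl group to bias the transition state, so a cis/trans mixture must be expected. A3 and A4 consume each other and compete for the C9 radical. The N–O bond of A1 still has to be cleaved reductively and the allyl group converted to the hydroxypropyl chain.
- Comparison: Alternative 1 is stronger on step count. The chosen route offers instead that both stereocentres are fixed by a reliable auxiliary aldol before the uncertain step, and that the uncertain step creates no stereocentre.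

**Alternative 2: copper-catalysed borylative three-component coupling around C3.**
- Disconnection: C2–C3 and C9–B; no ring is closed.
- Forward key step: a chiral bisphosphine–copper boryl species (from CuCl A9, monovalent copper, an alkoxide base and the diboron reagent A8) adds across the styrene A6, boron to C9 and copper to C3. The benzylic copper intermediate then adds to the aldehyde A7 to give A5, with C3 set and C2 as carbinol epimers. Oxidation of the C–B bond, phenol release and acid closure of O1–C2 would follow.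
- For it: it is the most convergent route and uses catalytic asymmetric induction. The C2 epimer mixture is harmless because the later closure through the benzylic cation converges on trans.
- Against it: three chemoselectivities must hold at once. The copper boryl must add to the styrene faster than to the carbonyl group of A7 and faster than to the C5 allyl group, and the benzylic copper must add to A7 faster than it is protonated. A6 is an ortho,ortho'-flanked styrene with a coordinating acetal next to the alkene, a demanding substrate for high enantioselectivity. The later acid closure must coexist with the silyl and acetal groups of A5.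
- Comparison: Alternative 2 is stronger on convergence and needs no stoichiometric auxiliary. The chosen route offers a key step with a single selectivity question, answered by polarity, and stereocentres from a substrate-independent aldol.

**Alternative 3: dirhodium carbene C–H insertion closing the C2–C3 bond.**
- Disconnection: C2–C3, with the dihydrofuran ring closed from an aryldiazoacetate.
- Forward key step: Rh2(S-PTTL)4 A12 (dirhodium tetrakis[N-phthaloyl-(S)-tert-leucinate], divalent rhodium) decomposes the diazo ester A11, and the carbene carbon C3 inserts into a benzylic C–H bond of the ArO–CH2–aryl unit to give the cis ester A10.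
- For it: it has the closest precedent for exactly this ring system, with high enantio- and cis-selectivity expected, and ring A is complete before the key step.
- Against it: A10 is cis, so C3 must be epimerised through an ester enolate that can also expel the aryloxide O1 (ring opening to a cinnamate), and the ester must then be reduced. The benzyl ethers of A10 can only be removed by hydrogenolysis before any enoate is present, which frees the ring B phenol together with the chain alcohol and forces re-protection. A11 needs a multi-step synthesis of a tetrasubstituted arylacetate and a diazo transfer.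
- Comparison: Alternative 3 is stronger on precedent. The chosen route offers the trans relationship directly, protecting groups that fit the endgame, and a dibromide (17) from which the C5 and C7 substituents are introduced independently.

Key step: step 9

Remark on the chemistry: atoms are numbered as in the dihydrobenzofuran of 37 throughout, also in the lactone and ketene acetal precursors (C9 is the CH2O carbon on C3). The transient sp3 centres of 15 and 16 are left unassigned in their SMILES because all isomers converge on 17. Every operation that involves a Z-enoate (steps 19–22) is assumed to be run with exclusion of light.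

## Route

Step 1
Reactants: 1 vanillin (4-hydroxy-3-methoxybenzaldehyde)
Product: 2 3-methoxy-4-(methoxymethoxy)benzaldehyde
Conditions: MOMCl, i-Pr2NEt, CH2Cl2, 0 °C → rt
Reagents that add atoms: chloromethyl methyl ether, COCCl
Why: O-alkylation of the phenoxide by an α-chloro ether (Williamson type); the acetal survives all basic, organometallic, palladium and fluoride steps and is removed only at the end.

Step 2
Reactants: 3 (4R)-4-benzyl-1,3-oxazolidin-2-one; 4 methyl 4-chloro-4-oxobutanoate
Product: 5 methyl 4-[(4R)-4-benzyl-2-oxo-1,3-oxazolidin-3-yl]-4-oxobutanoate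
Conditions: n-BuLi, THF, −78 °C; then 4, −78 → 0 °C
Reagents that add atoms: none
Why: N-acylation of the lithiated oxazolidinone by an acid chloride, the standard entry to Evans imides; the methyl ester is inert at this temperature.

Step 3
Reactants: 5 methyl 4-[(4R)-4-benzyl-2-oxo-1,3-oxazolidin-3-yl]-4-oxobutanoate; 2 3-methoxy-4-(methoxymethoxy)benzaldehyde
Product: 8 (4R)-4-benzyl-3-{[(2R,3R)-2-[3-methoxy-4-(methoxymethoxy)phenyl]-5-oxooxolan-3-yl]carbonyl}-1,3-oxazolidin-2-one (trans lactone), via dibutylboron Z-enolate 6 (not isolated), via open syn-aldol adduct 7 (not isolated)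
Conditions: Bu2BOTf, i-Pr2NEt, CH2Cl2, −78 → 0 °C; 2, −78 → 0 °C; pH 7 buffer, MeOH, H2O2, 0 °C; then PPTS (cat.), PhMe, 50 °C
Reagents that add atoms: none
Why: Evans syn-aldol reaction: the imide, not the methyl ester, is enolised to the Z-boron enolate 6, which adds to 2 through a Zimmerman–Traxler transition state on the face away from the benzyl group of the (R)-auxiliary and so sets both centres (future C3 and C2) in 7. Closure of the γ-hydroxy ester then gives the lactone, in which the syn-aldol relationship has become the trans ring relationship.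

Step 4
Reactants: 8 (4R)-4-benzyl-3-{[(2R,3R)-2-[3-methoxy-4-(methoxymethoxy)phenyl]-5-oxooxolan-3-yl]carbonyl}-1,3-oxazolidin-2-one
Product: 9 (2R,3R)-2-[3-methoxy-4-(methoxymethoxy)phenyl]-5-oxooxolane-3-carboxylic acid
Conditions: LiOH, H2O2, THF/H2O, 0 °C; Na2SO3; 1 M HCl to pH 3, 0 °C
Reagents that add atoms: hydrogen peroxide, OO
Why: Hydroperoxide attacks the exocyclic imide carbonyl selectively (Evans auxiliary cleavage) and sulfite reduces the peracid; any lactone opened by hydroxide recloses on acidification because only the γ-lactone can form, and the auxiliary 3 is recovered.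

Step 5
Reactants: 9 (2R,3R)-2-[3-methoxy-4-(methoxymethoxy)phenyl]-5-oxooxolane-3-carboxylic acid
Product: 10 (4S,5R)-4-(hydroxymethyl)-5-[3-methoxy-4-(methoxymethoxy)phenyl]oxolan-2-one
Conditions: BH3·SMe2, THF, 0 °C → rt; MeOH quench
Reagents that add atoms: none
Why: Borane reduces a free carboxylic acid through its acyloxyborane much faster than a lactone, a chemoselectivity well established for paraconic acids; neither stereocentre is touched (the descriptor at C4 changes only because of the priority rules).

Step 6
Reactants: 10 (4S,5R)-4-(hydroxymethyl)-5-[3-methoxy-4-(methoxymethoxy)phenyl]oxolan-2-one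
Product: 11 (4S,5R)-4-({[tert-butyl(dimethyl)silyl]oxy}methyl)-5-[3-methoxy-4-(methoxymethoxy)phenyl]oxolan-2-one
Conditions: TBSCl, imidazole, DMF, rt
Reagents that add atoms: tert-butyl(chloro)dimethylsilane, CC(C)(C)[Si](C)(C)Cl
Why: Standard silylation of a primary alcohol; a silyl ether instead of an acyl group on C9 leaves the lactone enolate of step 7 without an electrophilic carbonyl in reach and later tolerates the aryllithium of step 10.

Step 7
Reactants: 11 (4S,5R)-4-({[tert-butyl(dimethyl)silyl]oxy}methyl)-5-[3-methoxy-4-(methoxymethoxy)phenyl]oxolan-2-one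
Product: 12 tert-butyl{[(4S,5R)-4-({[tert-butyl(dimethyl)silyl]oxy}methyl)-5-[3-methoxy-4-(methoxymethoxy)phenyl]-4,5-dihydrofuran-2-yl]oxy}dimethylsilane (cyclic silyl ketene acetal)
Conditions: LiN(i-Pr)2, THF, −78 °C; TBSCl, DMPU, −78 → 0 °C; pentane, filtration, used crude
Reagents that add atoms: tert-butyl(chloro)dimethylsilane, CC(C)(C)[Si](C)(C)Cl
Why: Kinetic deprotonation of the lactone and O-silylation of the enolate in the presence of a dipolar aprotic cosolvent gives the silyl ketene acetal. The β- and γ-carbons (C3, C2) are not acidic and keep their configuration, and the moisture-sensitive product is not chromatographed.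

Step 8
Reactants: 13 coumalic acid (2-oxo-2H-pyran-5-carboxylic acid)
Product: 14 3,5-dibromo-2H-pyran-2-one
Conditions: N-bromosuccinimide, LiOAc, MeCN/H2O, rt
Reagents that add atoms: N-bromosuccinimide, O=C1CCC(=O)N1Br
Why: Electrophilic bromination at C3 and ipso bromodecarboxylation at C5 of the pyrone carboxylic acid, a known one-pot preparation of this dibromopyrone.

Step 9
Reactants: 12 tert-butyl{[(4S,5R)-4-({[tert-butyl(dimethyl)silyl]oxy}methyl)-5-[3-methoxy-4-(methoxymethoxy)phenyl]-4,5-dihydrofuran-2-yl]oxy}dimethylsilane; 14 3,5-dibromo-2H-pyran-2-one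
Product: 17 tert-butyl({(2R,3S)-5,7-dibromo-2-[3-methoxy-4-(methoxymethoxy)phenyl]-2,3-dihydro-1-benzofuran-3-yl}methoxy)dimethylsilane, via bridged lactone cycloadduct 15 (not isolated), via cis-fused dihydroarene 16 (not isolated)
Conditions: 14 (1.5 equiv), 2,6-lutidine (0.3 equiv), PhMe, 60 → 110 °C, sealed tube
Reagents that add atoms: none
Why: Proposed new method: the electron-rich cyclic silyl ketene acetal 12 should add to the electron-poor pyrone 14 in an inverse-electron-demand [4+2] cycloaddition; the closest known reaction type is the benzannulation of 3,5-dibromo-2-pyrone and 3-carbomethoxy-2-pyrone with acyclic ketene acetals and enol ethers, whereas a lactone-derived cyclic silyl ketene acetal has not been used as the 2π partner. The donor carbon of 12 (future C3a) bonds to C6 of 14, the terminus of its vinylogous acceptor system, and the acetal carbon (future C7a) bonds to the bromine-bearing C3, which gives the bridged lactone 15. Retro-[4+2] loss of carbon dioxide from 15 gives the cis-fused dihydroarene 16, and 1,2-elimination of tert-butyldimethylsilanol across C7a–C3a aromatises it to 17. Ring A is closed by intermolecular [4+2] annulation, both of its new bonds (C3a–C4 and C7a–C7) being made in the cycloaddition, while the lactone bridge that closes at the same time is extruded again. No lasting stereocentre is formed: the sp3 centres created at C3a, C7a and the bridgeheads disappear on aromatisation, so facial and endo/exo selectivity are irrelevant, and C2 and C3 are non-acidic spectators. The step needs regioselectivity, which the matched polarity of the two partners secures and which places the bromines at C7 and C5, and it needs loss of the silyloxy group rather than of O1 from C7a. Silanolate is the better nucleofuge and its departure leaves a cation stabilised by the ring oxygen, and the hindered pyridine base keeps the medium free of acid that could protonate O1 or hydrolyse 12.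

Step 10
Reactants: 17 tert-butyl({(2R,3S)-5,7-dibromo-2-[3-methoxy-4-(methoxymethoxy)phenyl]-2,3-dihydro-1-benzofuran-3-yl}methoxy)dimethylsilane
Product: 20 (2R,3S)-5-bromo-3-({[tert-butyl(dimethyl)silyl]oxy}methyl)-2-[3-methoxy-4-(methoxymethoxy)phenyl]-2,3-dihydro-1-benzofuran-7-ol, via C7 aryllithium 18 (not isolated), via dimethyl arylboronate 19 (not isolated)
Conditions: n-BuLi (1.05 equiv), THF, −78 °C; B(OMe)3, −78 → 0 °C; H2O2, NaOH (aq.), 0 °C
Reagents that add atoms: hydrogen peroxide, OO
Why: Bromine–lithium exchange is fastest at the bromide flanked by O1 (inductive stabilisation and coordination of lithium by the ring oxygen, as in 2,4-dibromoanisole), so only C7 is metalated at −78 °C. Borylation and oxidation of the C–B bond give the phenol, while the C5 bromide, the silyl ether and the acetal are untouched.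

Step 11
Reactants: 20 (2R,3S)-5-bromo-3-({[tert-butyl(dimethyl)silyl]oxy}methyl)-2-[3-methoxy-4-(methoxymethoxy)phenyl]-2,3-dihydro-1-benzofuran-7-ol
Product: 21 tert-butyl({(2R,3S)-5-bromo-7-methoxy-2-[3-methoxy-4-(methoxymethoxy)phenyl]-2,3-dihydro-1-benzofuran-3-yl}methoxy)dimethylsilane
Conditions: MeI, K2CO3, DMF, rt
Reagents that add atoms: iodomethane, CI
Why: Williamson methylation of the only free phenol; the ring B oxygen is blocked as its acetal, so no regiochemical question arises.

Step 12
Reactants: 22 prop-2-en-1-ol (allyl alcohol)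
Product: 23 tert-butyl(diphenyl)(prop-2-en-1-yloxy)silane
Conditions: TBDPSCl, imidazole, CH2Cl2, rt
Reagents that add atoms: tert-butyl(chloro)diphenylsilane, CC(C)(C)[Si](Cl)(c1ccccc1)c1ccccc1
Why: Routine silylation; the tert-butyldiphenylsilyl ether is far more stable to acid than the tert-butyldimethylsilyl ether on C9, which allows the two primary alcohols to be released in sequence.

Step 13
Reactants: 21 tert-butyl({(2R,3S)-5-bromo-7-methoxy-2-[3-methoxy-4-(methoxymethoxy)phenyl]-2,3-dihydro-1-benzofuran-3-yl}methoxy)dimethylsilane; 23 tert-butyl(diphenyl)(prop-2-en-1-yloxy)silane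
Product: 25 tert-butyl(3-{(2R,3S)-3-({[tert-butyl(dimethyl)silyl]oxy}methyl)-7-methoxy-2-[3-methoxy-4-(methoxymethoxy)phenyl]-2,3-dihydro-1-benzofuran-5-yl}propoxy)diphenylsilane, via B-alkyl-9-BBN borane 24 (not isolated)
Conditions: 23, 9-BBN-H, THF, 0 °C → rt; then 21, PdCl2(dppf) (dppf = 1,1'-bis(diphenylphosphino)ferrocene), K3PO4 (aq.), THF/DMF, 65 °C
Reagents that add atoms: none
Why: Anti-Markovnikov hydroboration of 23 gives the primary alkylborane 24, which undergoes B-alkyl Suzuki–Miyaura coupling with the single remaining aryl bromide (oxidative addition to zerovalent palladium formed from the divalent palladium precatalyst, base-assisted transmetalation, reductive elimination). The wide-bite-angle ligand dppf disfavours β-hydride elimination from the alkylpalladium intermediate.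

Step 14
Reactants: 25 tert-butyl(3-{(2R,3S)-3-({[tert-butyl(dimethyl)silyl]oxy}methyl)-7-methoxy-2-[3-methoxy-4-(methoxymethoxy)phenyl]-2,3-dihydro-1-benzofuran-5-yl}propoxy)diphenylsilane
Product: 26 {(2R,3S)-5-{3-[(tert-butyldiphenylsilyl)oxy]propyl}-7-methoxy-2-[3-methoxy-4-(methoxymethoxy)phenyl]-2,3-dihydro-1-benzofuran-3-yl}methanol
Conditions: camphorsulfonic acid (0.1 equiv), MeOH/CH2Cl2, 0 °C
Reagents that add atoms: none
Why: Acid-catalysed methanolysis removes the primary tert-butyldimethylsilyl ether, while the much more acid-stable tert-butyldiphenylsilyl ether and the aryl acetal survive catalytic acid at 0 °C.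

Step 15
Reactants: 27 4-hydroxybenzaldehyde
Product: 28 4-(methoxymethoxy)benzaldehyde
Conditions: MOMCl, i-Pr2NEt, CH2Cl2, 0 °C → rt
Reagents that add atoms: chloromethyl methyl ether, COCCl
Why: Same phenol protection as in step 1, so that all three phenols can be released together at the end.

Step 16
Reactants: 28 4-(methoxymethoxy)benzaldehyde; 29 malonic acid
Product: 30 (2E)-3-[4-(methoxymethoxy)phenyl]prop-2-enoic acid
Conditions: pyridine, piperidine (cat.), 90 °C; cold dilute acid work-up to pH 3
Reagents that add atoms: none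
Why: Knoevenagel–Doebner condensation with decarboxylation gives the E-cinnamic acid under thermodynamic control; the acetal is stable to the basic medium.

Step 17
Reactants: 26 {(2R,3S)-5-{3-[(tert-butyldiphenylsilyl)oxy]propyl}-7-methoxy-2-[3-methoxy-4-(methoxymethoxy)phenyl]-2,3-dihydro-1-benzofuran-3-yl}methanol; 30 (2E)-3-[4-(methoxymethoxy)phenyl]prop-2-enoic acid
Product: 31 {(2R,3S)-5-{3-[(tert-butyldiphenylsilyl)oxy]propyl}-7-methoxy-2-[3-methoxy-4-(methoxymethoxy)phenyl]-2,3-dihydro-1-benzofuran-3-yl}methyl (2E)-3-[4-(methoxymethoxy)phenyl]prop-2-enoate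
Conditions: EDC·HCl, DMAP (cat.), CH2Cl2, 0 °C → rt
Reagents that add atoms: none
Why: Steglich esterification of the primary C9 alcohol; the E-acid tolerates carbodiimide/DMAP activation without loss of geometry.

Step 18
Reactants: 31 {(2R,3S)-5-{3-[(tert-butyldiphenylsilyl)oxy]propyl}-7-methoxy-2-[3-methoxy-4-(methoxymethoxy)phenyl]-2,3-dihydro-1-benzofuran-3-yl}methyl (2E)-3-[4-(methoxymethoxy)phenyl]prop-2-enoate
Product: 32 {(2R,3S)-5-(3-hydroxypropyl)-7-methoxy-2-[3-methoxy-4-(methoxymethoxy)phenyl]-2,3-dihydro-1-benzofuran-3-yl}methyl (2E)-3-[4-(methoxymethoxy)phenyl]prop-2-enoate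
Conditions: HF·pyridine, pyridine, THF, 0 °C → rt
Reagents that add atoms: none
Why: Fluoride cleaves the Si–O bond of the primary silyl ether; the ester, the aryl acetals and the enoate are inert to pyridine-buffered HF.

Step 19
Reactants: 2 3-methoxy-4-(methoxymethoxy)benzaldehyde; 33 methyl [bis(2,2,2-trifluoroethoxy)phosphoryl]acetate
Product: 34 methyl (2Z)-3-[3-methoxy-4-(methoxymethoxy)phenyl]prop-2-enoate
Conditions: KN(SiMe3)2, 18-crown-6, THF, −78 °C
Reagents that add atoms: none
Why: Still–Gennari olefination: with the electron-poor trifluoroethyl phosphonate and a dissociated potassium counter-ion the kinetically formed oxaphosphetane collapses before it can equilibrate, which gives the Z-enoate. The minor E isomer is removed by chromatography at this small-molecule stage.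

Step 20
Reactants: 34 methyl (2Z)-3-[3-methoxy-4-(methoxymethoxy)phenyl]prop-2-enoate
Product: 35 (2Z)-3-[3-methoxy-4-(methoxymethoxy)phenyl]prop-2-enoic acid
Conditions: LiOH, THF/H2O, rt, dark; cold 1 M HCl to pH 3
Reagents that add atoms: lithium hydroxide, [Li+].[OH-]
Why: Saponification by acyl–oxygen cleavage; hydroxide attacks the carbonyl carbon and not the β-carbon, so the Z geometry is kept, and the brief cold acidification spares the acetal.

Step 21
Reactants: 32 {(2R,3S)-5-(3-hydroxypropyl)-7-methoxy-2-[3-methoxy-4-(methoxymethoxy)phenyl]-2,3-dihydro-1-benzofuran-3-yl}methyl (2E)-3-[4-(methoxymethoxy)phenyl]prop-2-enoate; 35 (2Z)-3-[3-methoxy-4-(methoxymethoxy)phenyl]prop-2-enoic acid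
Product: 36 3-{(2R,3S)-7-methoxy-2-[3-methoxy-4-(methoxymethoxy)phenyl]-3-[({(2E)-3-[4-(methoxymethoxy)phenyl]prop-2-enoyl}oxy)methyl]-2,3-dihydro-1-benzofuran-5-yl}propyl (2Z)-3-[3-methoxy-4-(methoxymethoxy)phenyl]prop-2-enoate
Conditions: PPh3, DIAD, THF, 0 °C → rt, dark
Reagents that add atoms: none
Why: Mitsunobu esterification: the primary alcohol is activated as its alkoxyphosphonium salt and displaced by the carboxylate of 35, so the Z-acid is never converted into an acyl electrophile that could isomerise by reversible conjugate addition.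

Step 22
Reactants: 36 3-{(2R,3S)-7-methoxy-2-[3-methoxy-4-(methoxymethoxy)phenyl]-3-[({(2E)-3-[4-(methoxymethoxy)phenyl]prop-2-enoyl}oxy)methyl]-2,3-dihydro-1-benzofuran-5-yl}propyl (2Z)-3-[3-methoxy-4-(methoxymethoxy)phenyl]prop-2-enoate
Product: 37 3-{(2R,3S)-2-(4-hydroxy-3-methoxyphenyl)-3-[({(2E)-3-(4-hydroxyphenyl)prop-2-enoyl}oxy)methyl]-7-methoxy-2,3-dihydro-1-benzofuran-5-yl}propyl (2Z)-3-(4-hydroxy-3-methoxyphenyl)prop-2-enoate (target)
Conditions: 3 M HCl (aq.), THF/i-PrOH, 40 °C, dark
Reagents that add atoms: none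
Why: Acid-catalysed hydrolysis of the three aryl methoxymethyl acetals through oxocarbenium ions; dilute aqueous acid in a poorly transesterifying alcohol at mild temperature should leave the two enoate esters, the Z-alkene and the C2–O1 ether intact.

## Compound list

1 | vanillin (4-hydroxy-3-methoxybenzaldehyde) | COc1cc(C=O)ccc1O | starting material
2 | 3-methoxy-4-(methoxymethoxy)benzaldehyde | COCOc1ccc(C=O)cc1OC | intermediate
3 | (4R)-4-benzyl-1,3-oxazolidin-2-one | O=C1N[C@H](Cc2ccccc2)CO1 | starting material
4 | methyl 4-chloro-4-oxobutanoate | COC(=O)CCC(=O)Cl | starting material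
5 | methyl 4-[(4R)-4-benzyl-2-oxo-1,3-oxazolidin-3-yl]-4-oxobutanoate | COC(=O)CCC(=O)N1C(=O)OC[C@H]1Cc1ccccc1 | intermediate
6 | dibutylboron Z-enolate of 5 | CCCCB(CCCC)O/C(N1C(=O)OC[C@H]1Cc1ccccc1)=C\CC(=O)OC | intermediate (not isolated)
7 | methyl (3R,4R)-3-{[(4R)-4-benzyl-2-oxo-1,3-oxazolidin-3-yl]carbonyl}-4-hydroxy-4-[3-methoxy-4-(methoxymethoxy)phenyl]butanoate | COC(=O)C[C@@H](C(=O)N1C(=O)OC[C@H]1Cc1ccccc1)[C@H](c1ccc(OCOC)c(OC)c1)O | intermediate (not isolated)
8 | (4R)-4-benzyl-3-{[(2R,3R)-2-[3-methoxy-4-(methoxymethoxy)phenyl]-5-oxooxolan-3-yl]carbonyl}-1,3-oxazolidin-2-one | O=C1C[C@@H](C(=O)N2C(=O)OC[C@H]2Cc2ccccc2)[C@H](c2ccc(OCOC)c(OC)c2)O1 | intermediate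
9 | (2R,3R)-2-[3-methoxy-4-(methoxymethoxy)phenyl]-5-oxooxolane-3-carboxylic acid | O=C1C[C@@H](C(=O)O)[C@H](c2ccc(OCOC)c(OC)c2)O1 | intermediate
10 | (4S,5R)-4-(hydroxymethyl)-5-[3-methoxy-4-(methoxymethoxy)phenyl]oxolan-2-one | O=C1C[C@@H](CO)[C@H](c2ccc(OCOC)c(OC)c2)O1 | intermediate
11 | (4S,5R)-4-({[tert-butyl(dimethyl)silyl]oxy}methyl)-5-[3-methoxy-4-(methoxymethoxy)phenyl]oxolan-2-one | O=C1C[C@@H](CO[Si](C)(C)C(C)(C)C)[C@H](c2ccc(OCOC)c(OC)c2)O1 | intermediate
12 | tert-butyl{[(4S,5R)-4-({[tert-butyl(dimethyl)silyl]oxy}methyl)-5-[3-methoxy-4-(methoxymethoxy)phenyl]-4,5-dihydrofuran-2-yl]oxy}dimethylsilane | CC(C)(C)[Si](C)(C)OC1=C[C@@H](CO[Si](C)(C)C(C)(C)C)[C@H](c2ccc(OCOC)c(OC)c2)O1 | intermediate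
13 | coumalic acid (2-oxo-2H-pyran-5-carboxylic acid) | O=C(O)C1=COC(=O)C=C1 | starting material
14 | 3,5-dibromo-2H-pyran-2-one | O=C1OC=C(Br)C=C1Br | intermediate
15 | bridged lactone cycloadduct (4,7-dibromo-2-oxabicyclo[2.2.2]oct-7-en-3-one core with the 2-silyloxytetrahydrofuran ring of 12 fused across C5–C6; acetal carbon bonded to the bromine-bearing bridgehead; new sp3 centres unassigned) | CC(C)(C)[Si](C)(C)OC12C(C3OC(=O)C2(Br)C=C3Br)[C@@H](CO[Si](C)(C)C(C)(C)C)[C@H](c2ccc(OCOC)c(OC)c2)O1 | intermediate (not isolated)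
16 | cis-fused (2R,3S)-5,7-dibromo-7a-{[tert-butyl(dimethyl)silyl]oxy}-3-({[tert-butyl(dimethyl)silyl]oxy}methyl)-2-[3-methoxy-4-(methoxymethoxy)phenyl]-2,3,3a,7a-tetrahydro-1-benzofuran (C3a, C7a unassigned) | CC(C)(C)[Si](C)(C)OC12C(C=C(Br)C=C2Br)[C@@H](CO[Si](C)(C)C(C)(C)C)[C@H](c2ccc(OCOC)c(OC)c2)O1 | intermediate (not isolated)
17 | tert-butyl({(2R,3S)-5,7-dibromo-2-[3-methoxy-4-(methoxymethoxy)phenyl]-2,3-dihydro-1-benzofuran-3-yl}methoxy)dimethylsilane | Brc1cc(Br)c2c(c1)[C@@H](CO[Si](C)(C)C(C)(C)C)[C@H](c1ccc(OCOC)c(OC)c1)O2 | intermediate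
18 | {(2R,3S)-5-bromo-3-({[tert-butyl(dimethyl)silyl]oxy}methyl)-2-[3-methoxy-4-(methoxymethoxy)phenyl]-2,3-dihydro-1-benzofuran-7-yl}lithium | Brc1cc([Li])c2c(c1)[C@@H](CO[Si](C)(C)C(C)(C)C)[C@H](c1ccc(OCOC)c(OC)c1)O2 | intermediate (not isolated)
19 | dimethyl {(2R,3S)-5-bromo-3-({[tert-butyl(dimethyl)silyl]oxy}methyl)-2-[3-methoxy-4-(methoxymethoxy)phenyl]-2,3-dihydro-1-benzofuran-7-yl}boronate | Brc1cc(B(OC)OC)c2c(c1)[C@@H](CO[Si](C)(C)C(C)(C)C)[C@H](c1ccc(OCOC)c(OC)c1)O2 | intermediate (not isolated)
20 | (2R,3S)-5-bromo-3-({[tert-butyl(dimethyl)silyl]oxy}methyl)-2-[3-methoxy-4-(methoxymethoxy)phenyl]-2,3-dihydro-1-benzofuran-7-ol | Brc1cc(O)c2c(c1)[C@@H](CO[Si](C)(C)C(C)(C)C)[C@H](c1ccc(OCOC)c(OC)c1)O2 | intermediate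
21 | tert-butyl({(2R,3S)-5-bromo-7-methoxy-2-[3-methoxy-4-(methoxymethoxy)phenyl]-2,3-dihydro-1-benzofuran-3-yl}methoxy)dimethylsilane | Brc1cc(OC)c2c(c1)[C@@H](CO[Si](C)(C)C(C)(C)C)[C@H](c1ccc(OCOC)c(OC)c1)O2 | intermediate
22 | prop-2-en-1-ol (allyl alcohol) | C=CCO | starting material
23 | tert-butyl(diphenyl)(prop-2-en-1-yloxy)silane | C=CCO[Si](c1ccccc1)(c1ccccc1)C(C)(C)C | intermediate
24 | 9-{3-[(tert-butyldiphenylsilyl)oxy]propyl}-9-borabicyclo[3.3.1]nonane | CC(C)(C)[Si](c1ccccc1)(c1ccccc1)OCCCB1C2CCCC1CCC2 | intermediate (not isolated)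
25 | tert-butyl(3-{(2R,3S)-3-({[tert-butyl(dimethyl)silyl]oxy}methyl)-7-methoxy-2-[3-methoxy-4-(methoxymethoxy)phenyl]-2,3-dihydro-1-benzofuran-5-yl}propoxy)diphenylsilane | CC(C)(C)[Si](c1ccccc1)(c1ccccc1)OCCCc1cc(OC)c2c(c1)[C@@H](CO[Si](C)(C)C(C)(C)C)[C@H](c1ccc(OCOC)c(OC)c1)O2 | intermediate
26 | {(2R,3S)-5-{3-[(tert-butyldiphenylsilyl)oxy]propyl}-7-methoxy-2-[3-methoxy-4-(methoxymethoxy)phenyl]-2,3-dihydro-1-benzofuran-3-yl}methanol | CC(C)(C)[Si](c1ccccc1)(c1ccccc1)OCCCc1cc(OC)c2c(c1)[C@@H](CO)[C@H](c1ccc(OCOC)c(OC)c1)O2 | intermediate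
27 | 4-hydroxybenzaldehyde | O=Cc1ccc(O)cc1 | starting material
28 | 4-(methoxymethoxy)benzaldehyde | COCOc1ccc(C=O)cc1 | intermediate
29 | malonic acid | OC(=O)CC(=O)O | starting material
30 | (2E)-3-[4-(methoxymethoxy)phenyl]prop-2-enoic acid | COCOc1ccc(/C=C/C(=O)O)cc1 | intermediate
31 | {(2R,3S)-5-{3-[(tert-butyldiphenylsilyl)oxy]propyl}-7-methoxy-2-[3-methoxy-4-(methoxymethoxy)phenyl]-2,3-dihydro-1-benzofuran-3-yl}methyl (2E)-3-[4-(methoxymethoxy)phenyl]prop-2-enoate | CC(C)(C)[Si](c1ccccc1)(c1ccccc1)OCCCc1cc(OC)c2c(c1)[C@@H](COC(=O)/C=C/c1ccc(OCOC)cc1)[C@H](c1ccc(OCOC)c(OC)c1)O2 | intermediate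
32 | {(2R,3S)-5-(3-hydroxypropyl)-7-methoxy-2-[3-methoxy-4-(methoxymethoxy)phenyl]-2,3-dihydro-1-benzofuran-3-yl}methyl (2E)-3-[4-(methoxymethoxy)phenyl]prop-2-enoate | OCCCc1cc(OC)c2c(c1)[C@@H](COC(=O)/C=C/c1ccc(OCOC)cc1)[C@H](c1ccc(OCOC)c(OC)c1)O2 | intermediate
33 | methyl [bis(2,2,2-trifluoroethoxy)phosphoryl]acetate | COC(=O)CP(=O)(OCC(F)(F)F)OCC(F)(F)F | starting material
34 | methyl (2Z)-3-[3-methoxy-4-(methoxymethoxy)phenyl]prop-2-enoate | COCOc1ccc(/C=C\C(=O)OC)cc1OC | intermediate
35 | (2Z)-3-[3-methoxy-4-(methoxymethoxy)phenyl]prop-2-enoic acid | COCOc1ccc(/C=C\C(=O)O)cc1OC | intermediate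
36 | 3-{(2R,3S)-7-methoxy-2-[3-methoxy-4-(methoxymethoxy)phenyl]-3-[({(2E)-3-[4-(methoxymethoxy)phenyl]prop-2-enoyl}oxy)methyl]-2,3-dihydro-1-benzofuran-5-yl}propyl (2Z)-3-[3-methoxy-4-(methoxymethoxy)phenyl]prop-2-enoate | COCOc1ccc(/C=C\C(=O)OCCCc2cc(OC)c3c(c2)[C@@H](COC(=O)/C=C/c2ccc(OCOC)cc2)[C@H](c2ccc(OCOC)c(OC)c2)O3)cc1OC | intermediate
37 | 3-{(2R,3S)-2-(4-hydroxy-3-methoxyphenyl)-3-[({(2E)-3-(4-hydroxyphenyl)prop-2-enoyl}oxy)methyl]-7-methoxy-2,3-dihydro-1-benzofuran-5-yl}propyl (2Z)-3-(4-hydroxy-3-methoxyphenyl)prop-2-enoate | COc1cc(/C=C\C(=O)OCCCc2cc(OC)c3c(c2)[C@@H](COC(=O)/C=C/c2ccc(O)cc2)[C@H](c2ccc(O)c(OC)c2)O3)ccc1O | target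

## Step count and least certain steps

Total step count: 22. Longest linear sequence: 15 steps (steps 1, 3, 4, 5, 6, 7, 9, 10, 11, 13, 14, 17, 18, 21, 22; from 1 to 37).

**Step 9 (key step, proposed new method).**
- What may go wrong: the addition may proceed stepwise, with conjugate attack of 12 at C6 of 14 followed by silyl transfer to the pyrone oxygen instead of closure of the second bond. Compound 12 may be protodesilylated back to 11 by adventitious acid. Decarboxylation of 15 may be incomplete at 110 °C. During aromatisation of 16 the ring oxygen O1 may be lost from C7a instead of the silyloxy group, which opens the dihydrofuran ring.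
- Fallback, with known reactions only; it sets out from 2 and 3 and comes back at 17, and it also makes the ketene acetal of step 7 unnecessary. 2-Hydroxyphenylacetic acid is dibrominated (Br2, AcOH) to 2-(3,5-dibromo-2-hydroxyphenyl)acetic acid F1. MOMCl and i-Pr2NEt convert it into methoxymethyl 2-[3,5-dibromo-2-(methoxymethoxy)phenyl]acetate F2, whose ester is saponified (LiOH) to 2-[3,5-dibromo-2-(methoxymethoxy)phenyl]acetic acid F3. Acylation of lithiated 3 with the pivaloyl mixed anhydride of F3 gives (4R)-4-benzyl-3-{[3,5-dibromo-2-(methoxymethoxy)phenyl]acetyl}-1,3-oxazolidin-2-one F4. A Bu2BOTf/i-Pr2NEt aldol reaction with 2 gives the syn aldol (4R)-4-benzyl-3-{(2R,3R)-2-[3,5-dibromo-2-(methoxymethoxy)phenyl]-3-hydroxy-3-[3-methoxy-4-(methoxymethoxy)phenyl]propanoyl}-1,3-oxazolidin-2-one F5, in which the auxiliary sets C3. LiBH4 removes the auxiliary to give (1R,2S)-2-[3,5-dibromo-2-(methoxymethoxy)phenyl]-1-[3-methoxy-4-(methoxymethoxy)phenyl]propane-1,3-diol F6. HCl in MeOH/THF cleaves both acetals and ionises the benzylic carbinol, and the ortho phenol closes the ring stereoconvergently to the trans compound 4-[(2R,3S)-5,7-dibromo-3-(hydroxymethyl)-2,3-dihydro-1-benzofuran-2-yl]-2-methoxyphenol F7. MOMCl and K2CO3 in acetone re-protect the phenol only, giving {(2R,3S)-5,7-dibromo-2-[3-methoxy-4-(methoxymethoxy)phenyl]-2,3-dihydro-1-benzofuran-3-yl}methanol F8, and TBSCl/imidazole then gives 17.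

**Step 10.**
- What may go wrong: exchange at C5 as well as C7, double exchange, or protonation of 18 before it is borylated, each of which erodes the differentiation of the two bromides.
- Fallback; it sets out from 17 and comes back at 25. The bromides are differentiated by palladium instead of lithium. 17 is coupled directly with borane 24 (PdCl2(dppf), K3PO4, THF/DMF) at the less hindered C5 bromide para to O1, to give tert-butyl(3-{(2R,3S)-7-bromo-3-({[tert-butyl(dimethyl)silyl]oxy}methyl)-2-[3-methoxy-4-(methoxymethoxy)phenyl]-2,3-dihydro-1-benzofuran-5-yl}propoxy)diphenylsilane F9. The remaining C7 bromide is then methoxylated by palladium-catalysed C–O coupling with methanol (Pd2(dba)3, the biaryl phosphine tBuBrettPhos, NaOt-Bu, 1,4-dioxane, 50 °C), which gives 25. The site selectivity of the first coupling rests on a smaller bias than the lithium exchange, which is why this order is the second choice.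

**Step 21.**
- What may go wrong: Z to E isomerisation of the enoate through reversible addition of the phosphine, or alkylation of the hydrazide by-product instead of the carboxylate.
- Fallback; it sets out from 32, 33 and 2 and comes back at 36. The Z-alkene is built on the substrate. Controlled saponification of 33 gives [bis(2,2,2-trifluoroethoxy)phosphoryl]acetic acid F10. EDC/DMAP coupling of F10 to 32 gives 3-{(2R,3S)-7-methoxy-2-[3-methoxy-4-(methoxymethoxy)phenyl]-3-[({(2E)-3-[4-(methoxymethoxy)phenyl]prop-2-enoyl}oxy)methyl]-2,3-dihydro-1-benzofuran-5-yl}propyl [bis(2,2,2-trifluoroethoxy)phosphoryl]acetate F11. Still–Gennari olefination of F11 with aldehyde 2 (KN(SiMe3)2, 18-crown-6, THF, −78 °C) gives 36.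

**Step 22.**
- What may go wrong: slow cleavage of three aryl acetals forces long acid exposure, with alcoholysis of an enoate ester, Z to E drift, or ionisation of the C2–O1 bond.
- Fallback; it sets out from 32 and 35 and comes back at 37. The acid treatment is moved ahead of the Z-ester. The same aqueous HCl conditions applied to 32 give {(2R,3S)-2-(4-hydroxy-3-methoxyphenyl)-5-(3-hydroxypropyl)-7-methoxy-2,3-dihydro-1-benzofuran-3-yl}methyl (2E)-3-(4-hydroxyphenyl)prop-2-enoate F12, and applied to 35 give (2Z)-3-(4-hydroxy-3-methoxyphenyl)prop-2-enoic acid F13, which is purified as a small molecule. A Mitsunobu esterification of F12 with F13 (PPh3, DIAD, THF, 0 °C, dark) then gives 37 directly; the carboxylic acid is far more acidic than the phenols and is the nucleophile that is alkylated.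

## Further compounds

F1 | step 9 | 2-(3,5-dibromo-2-hydroxyphenyl)acetic acid | OC(=O)Cc1cc(Br)cc(Br)c1O
F2 | step 9 | methoxymethyl 2-[3,5-dibromo-2-(methoxymethoxy)phenyl]acetate | COCOC(=O)Cc1cc(Br)cc(Br)c1OCOC
F3 | step 9 | 2-[3,5-dibromo-2-(methoxymethoxy)phenyl]acetic acid | OC(=O)Cc1cc(Br)cc(Br)c1OCOC
F4 | step 9 | (4R)-4-benzyl-3-{[3,5-dibromo-2-(methoxymethoxy)phenyl]acetyl}-1,3-oxazolidin-2-one | COCOc1c(Br)cc(Br)cc1CC(=O)N1C(=O)OC[C@H]1Cc1ccccc1
F5 | step 9 | (4R)-4-benzyl-3-{(2R,3R)-2-[3,5-dibromo-2-(methoxymethoxy)phenyl]-3-hydroxy-3-[3-methoxy-4-(methoxymethoxy)phenyl]propanoyl}-1,3-oxazolidin-2-one | COCOc1c(Br)cc(Br)cc1[C@@H](C(=O)N1C(=O)OC[C@H]1Cc1ccccc1)[C@H](c1ccc(OCOC)c(OC)c1)O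
F6 | step 9 | (1R,2S)-2-[3,5-dibromo-2-(methoxymethoxy)phenyl]-1-[3-methoxy-4-(methoxymethoxy)phenyl]propane-1,3-diol | COCOc1c(Br)cc(Br)cc1[C@@H](CO)[C@H](c1ccc(OCOC)c(OC)c1)O
F7 | step 9 | 4-[(2R,3S)-5,7-dibromo-3-(hydroxymethyl)-2,3-dihydro-1-benzofuran-2-yl]-2-methoxyphenol | Brc1cc(Br)c2c(c1)[C@@H](CO)[C@H](c1ccc(O)c(OC)c1)O2
F8 | step 9 | {(2R,3S)-5,7-dibromo-2-[3-methoxy-4-(methoxymethoxy)phenyl]-2,3-dihydro-1-benzofuran-3-yl}methanol | Brc1cc(Br)c2c(c1)[C@@H](CO)[C@H](c1ccc(OCOC)c(OC)c1)O2
F9 | step 10 | tert-butyl(3-{(2R,3S)-7-bromo-3-({[tert-butyl(dimethyl)silyl]oxy}methyl)-2-[3-methoxy-4-(methoxymethoxy)phenyl]-2,3-dihydro-1-benzofuran-5-yl}propoxy)diphenylsilane | CC(C)(C)[Si](c1ccccc1)(c1ccccc1)OCCCc1cc(Br)c2c(c1)[C@@H](CO[Si](C)(C)C(C)(C)C)[C@H](c1ccc(OCOC)c(OC)c1)O2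
F10 | step 21 | [bis(2,2,2-trifluoroethoxy)phosphoryl]acetic acid | OC(=O)CP(=O)(OCC(F)(F)F)OCC(F)(F)F
F11 | step 21 | 3-{(2R,3S)-7-methoxy-2-[3-methoxy-4-(methoxymethoxy)phenyl]-3-[({(2E)-3-[4-(methoxymethoxy)phenyl]prop-2-enoyl}oxy)methyl]-2,3-dihydro-1-benzofuran-5-yl}propyl [bis(2,2,2-trifluoroethoxy)phosphoryl]acetate | O=C(CP(=O)(OCC(F)(F)F)OCC(F)(F)F)OCCCc1cc(OC)c2c(c1)[C@@H](COC(=O)/C=C/c1ccc(OCOC)cc1)[C@H](c1ccc(OCOC)c(OC)c1)O2
F12 | step 22 | {(2R,3S)-2-(4-hydroxy-3-methoxyphenyl)-5-(3-hydroxypropyl)-7-methoxy-2,3-dihydro-1-benzofuran-3-yl}methyl (2E)-3-(4-hydroxyphenyl)prop-2-enoate | OCCCc1cc(OC)c2c(c1)[C@@H](COC(=O)/C=C/c1ccc(O)cc1)[C@H](c1ccc(O)c(OC)c1)O2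
F13 | step 22 | (2Z)-3-(4-hydroxy-3-methoxyphenyl)prop-2-enoic acid | COc1cc(/C=C\C(=O)O)ccc1O
A1 | alternative 1 | trans-5-allyl-7-methoxy-2-[3-methoxy-4-(triisopropylsilyloxy)phenyl]-3-[(2,2,6,6-tetramethylpiperidin-1-yloxy)methyl]-2,3-dihydrobenzofuran | C=CCc1cc(OC)c2c(c1)[C@@H](CON1C(C)(C)CCCC1(C)C)[C@H](c1ccc(O[Si](C(C)C)(C(C)C)C(C)C)c(OC)c1)O2
A2 | alternative 1 | 5-allyl-1-iodo-3-methoxy-2-{[(1R)-1-[3-methoxy-4-(triisopropylsilyloxy)phenyl]prop-2-en-1-yl]oxy}benzene | C=CCc1cc(OC)c(O[C@H](C=C)c2ccc(O[Si](C(C)C)(C(C)C)C(C)C)c(OC)c2)c(I)c1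
A3 | alternative 1 | tributylstannane | CCCC[SnH](CCCC)CCCC
A4 | alternative 1 | 2,2,6,6-tetramethylpiperidin-1-oxyl | CC1(C)CCCC(C)(C)N1[O]
A5 | alternative 2 | (2R)-2-[5-allyl-3-methoxy-2-(methoxymethoxy)phenyl]-1-[3-methoxy-4-(triisopropylsilyloxy)phenyl]-3-(4,4,5,5-tetramethyl-1,3,2-dioxaborolan-2-yl)propan-1-ol (carbinol epimers) | C=CCc1cc(OC)c(OCOC)c(c1)[C@@H](CB1OC(C)(C)C(C)(C)O1)C(O)c1ccc(O[Si](C(C)C)(C(C)C)C(C)C)c(OC)c1
A6 | alternative 2 | 5-allyl-1-ethenyl-3-methoxy-2-(methoxymethoxy)benzene | C=CCc1cc(OC)c(OCOC)c(C=C)c1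
A7 | alternative 2 | 3-methoxy-4-(triisopropylsilyloxy)benzaldehyde | O=Cc1ccc(O[Si](C(C)C)(C(C)C)C(C)C)c(OC)c1
A8 | alternative 2 | bis(pinacolato)diboron | CC1(C)OB(OC1(C)C)B1OC(C)(C)C(C)(C)O1
A9 | alternative 2 | copper chloride CuCl | Cl[Cu]
A10 | alternative 3 | methyl (2R,3S)-2-(4-benzyloxy-3-methoxyphenyl)-5-(3-benzyloxypropyl)-7-methoxy-2,3-dihydro-1-benzofuran-3-carboxylate (cis) | c1ccccc1COCCCc1cc(OC)c2c(c1)[C@H](C(=O)OC)[C@H](c1ccc(OCc3ccccc3)c(OC)c1)O2
A11 | alternative 3 | methyl 2-diazo-2-{2-[(4-benzyloxy-3-methoxyphenyl)methoxy]-5-(3-benzyloxypropyl)-3-methoxyphenyl}acetate | COC(=O)C(=[N+]=[N-])c1cc(CCCOCc2ccccc2)cc(OC)c1OCc1ccc(OCc2ccccc2)c(OC)c1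
A12 | alternative 3 | Rh2(S-PTTL)4, dirhodium tetrakis[N-phthaloyl-(S)-tert-leucinate] | [Rh+2].[Rh+2].CC(C)(C)[C@H](N1C(=O)c2ccccc2C1=O)C(=O)[O-].CC(C)(C)[C@H](N1C(=O)c2ccccc2C1=O)C(=O)[O-].CC(C)(C)[C@H](N1C(=O)c2ccccc2C1=O)C(=O)[O-].CC(C)(C)[C@H](N1C(=O)c2ccccc2C1=O)C(=O)[O-]
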